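**Retrosynthetic overview**
1. The (E)-enol ester is made second to last by copper-catalysed C–O coupling of an (E)-alkenyltrifluoroborate (from the ring aldehyde by Takai–Utimoto olefination) with 3-methylbut-2-enoic acid; the two free alcohols are unmasked last.
2. The cycloheptenone (the only ring of the target, formed last) comes from ring-closing metathesis between an allyl group on the quaternary carbon and an α-methylene ketone.
3. The open-chain metathesis precursor comes from retro-Claisen opening of a 2-acetylcyclohexanone; this cyclohexanone template (first ring, later opened) carries the three contiguous stereocentres.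
4. On the template, C-7 (target ring numbering) is set by an organocatalytic Michael/aldol sequence, C-6 by trans α'-alkylation, and quaternary C-5 by cuprate methylation after 1,2-addition and oxidative allylic transposition.
5. The side-chain carbinol is set separately by ketoreductase reduction of a chloro enone, and the fragment is joined as a Grignard reagent.

Assumption: the (S)-diarylprolinol catalyst (step 5) and the screened ketoreductase (step 2) give the configurations drawn; if not, the enantiomeric catalyst or an enzyme of opposite selectivity from the same panel is used.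
Abbreviations: TBS = tert-butyldimethylsilyl, PMB = 4-methoxybenzyl, DMP = Dess–Martin periodinane.

**Step 1**
Reactants: 1 3-chloro-N-methoxy-N-methylpropanamide; 2 isopropenylmagnesium bromide
Product: 3 5-chloro-2-methylpent-1-en-3-one
Conditions: THF, −20 → 0 °C; cold aq. NH4Cl
Reagents that add atoms: none
Why: Weinreb ketone synthesis; the chelated tetrahedral intermediate stops at the ketone, which is used cold and at once.

**Step 2**
Reactants: 3 5-chloro-2-methylpent-1-en-3-one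
Product: 4 (3R)-5-chloro-2-methylpent-1-en-3-ol
Conditions: ketoreductase (R-selective, NADPH-dependent), NADP+ (cat.), i-PrOH (10% v/v), phosphate buffer pH 7.0, 30 °C
Reagents that add atoms: none
Why: Enzymatic asymmetric carbonyl reduction by a ketoreductase (NADPH-dependent alcohol dehydrogenase class) delivers hydride to one face of the ketone and sets the side-chain carbinol as R; isopropanol recycles the cofactor.

**Step 3**
Reactants: 4 (3R)-5-chloro-2-methylpent-1-en-3-ol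
Product: 5 (3R)-3-(TBSO)-5-chloro-2-methylpent-1-ene
Conditions: TBSCl, imidazole, DMF, rt
Reagents that add atoms: tert-butyldimethylsilyl chloride, CC(C)(C)[Si](C)(C)Cl
Why: Standard silylation of the secondary allylic alcohol; the stereocentre is untouched.

**Step 4**
Reactants: 6 (tert-butyldimethylsilyloxy)acetaldehyde; 7 (triphenylphosphoranylidene)acetaldehyde
Product: 8 (2E)-4-(TBSO)but-2-enal
Conditions: toluene, 80 °C
Reagents that add atoms: none
Why: Wittig olefination with a stabilised formyl ylide gives the E-enal.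

**Step 5**
Reactants: 8 (2E)-4-(TBSO)but-2-enal; 9 allyl acetoacetate
Product: 11 allyl (6R)-6-(TBSOCH2)-2-oxocyclohex-3-ene-1-carboxylate (C-1 epimers), via Michael adduct 10 (not isolated)
Conditions: (S)-2-[diphenyl(trimethylsilyloxy)methyl]pyrrolidine (10 mol%), PhCO2H (10 mol%), toluene, rt; then pyrrolidine/AcOH (20 mol%), 40 °C
Reagents that add atoms: none
Why: Iminium-catalysed asymmetric Michael addition of the β-keto ester to the enal (one face of the iminium ion shielded by the diarylsilyloxymethyl group) sets the first ring stereocentre, then an amine/acid intramolecular aldol condensation closes the cyclohexenone.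

**Step 6**
Reactants: 11 allyl (6R)-6-(TBSOCH2)-2-oxocyclohex-3-ene-1-carboxylate
Product: 12 (5R)-5-(TBSOCH2)cyclohex-2-en-1-one
Conditions: Pd(OAc)2 (2 mol%), PPh3 (8 mol%), HCO2H, Et3N, THF, rt
Reagents that add atoms: none
Why: Tsuji palladium-catalysed deallylation–decarboxylation of the allyl β-keto ester under neutral conditions; formate reduces the π-allyl fragment and the silyl ether survives.

**Step 7**
Reactants: 12 (5R)-5-(TBSOCH2)cyclohex-2-en-1-one
Product: 13 (5R,6R)-5-(TBSOCH2)-6-(PMBOCH2)cyclohex-2-en-1-one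
Conditions: LiN(iPr)2 (1.05 equiv), THF, −78 °C; PMBOCH2Cl, −78 → −40 °C
Reagents that add atoms: 4-methoxybenzyl chloromethyl ether, COc1ccc(COCCl)cc1
Why: Kinetic α'-enolate alkylation of the enone; the electrophile enters anti to the C-5 substituent and the trans (diequatorial) product is also the thermodynamic one.

**Step 8**
Reactants: 13 (5R,6R)-5-(TBSOCH2)-6-(PMBOCH2)cyclohex-2-en-1-one; 5 (3R)-3-(TBSO)-5-chloro-2-methylpent-1-ene
Product: 15 (5R,6R)-1-[(3R)-3-(TBSO)-4-methylpent-4-enyl]-5-(TBSOCH2)-6-(PMBOCH2)cyclohex-2-en-1-ol (both C-1 epimers), via Grignard reagent 14 (not isolated)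
Conditions: 5 (1.5 equiv), Mg, THF, 50 °C; then 13, LaCl3·2LiCl (30 mol%), THF, −78 → 0 °C; aq. NH4Cl
Reagents that add atoms: none
Why: Grignard formation and LaCl3-promoted 1,2-addition to the enone carbonyl, which suppresses enolisation and β-alkoxy elimination; the new carbinol centre is removed in the next step.

**Step 9**
Reactants: 15 the tertiary allylic alcohol from step 8
Product: 16 (4S,5R)-3-[(3R)-3-(TBSO)-4-methylpent-4-enyl]-4-(PMBOCH2)-5-(TBSOCH2)cyclohex-2-en-1-one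
Conditions: pyridinium chlorochromate [C5H5NH][CrO3Cl], 4 Å MS, CH2Cl2, rt
Reagents that add atoms: none
Why: Oxidative 1,3-allylic transposition (Dauben type): [3,3] shift of the chromate ester and oxidation give the β-substituted enone.

**Step 10**
Reactants: 16 the enone from step 9
Product: 18 (3S,4S,5R)-3-methyl-3-[(3R)-3-(TBSO)-4-methylpent-4-enyl]-4-(PMBOCH2)-5-(TBSOCH2)cyclohexan-1-one, via TMS enol ether 17 (not isolated)
Conditions: Me2CuLi (3 equiv, from MeLi and CuI), Me3SiCl, Et2O/THF, −78 → −20 °C; then 1 M HCl, THF, 0 °C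
Reagents that add atoms: lithium dimethylcuprate, [Li+].C[Cu-]C
Why: Cuprate conjugate addition creates the quaternary centre by axial attack on the half-chair with both ring substituents equatorial, anti to the C-5 substituent (the 5-substituted cyclohexenone rule), so the methyl ends up cis to CH2OPMB.

**Step 11**
Reactants: 18 the ketone from step 10
Product: 19 (3S,4S,5S)-2-(1-hydroxyethyl)-5-methyl-5-[(3R)-3-(TBSO)-4-methylpent-4-enyl]-4-(PMBOCH2)-3-(TBSOCH2)cyclohexan-1-one (epimers at C-2 and at the carbinol)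
Conditions: LiN(iPr)2, THF, −78 °C; MeCHO, −78 °C; aq. NH4Cl
Reagents that add atoms: acetaldehyde, CC=O
Why: Kinetic deprotonation occurs at the CH2 remote from the quaternary carbon, and the lithium enolate undergoes aldol addition to acetaldehyde.

**Step 12**
Reactants: 19 the aldol from step 11
Product: 20 (3S,4S,5S)-2-acetyl-5-methyl-5-[(3R)-3-(TBSO)-4-methylpent-4-enyl]-4-(PMBOCH2)-3-(TBSOCH2)cyclohexan-1-one (keto/enol)
Conditions: DMP, CH2Cl2, rt
Reagents that add atoms: none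
Why: Dess–Martin oxidation of the β-hydroxy ketone to the β-diketone.

**Step 13**
Reactants: 20 the β-diketone from step 12
Product: 21 (3S,4S,5R)-3-methyl-3-[(3R)-3-(TBSO)-4-methylpent-4-enyl]-4-(PMBOCH2)-5-(TBSOCH2)-7-oxooctanoic acid
Conditions: KOH, MeOH/H2O, 60 °C; then 1 M HCl to pH 3, 0 °C
Reagents that add atoms: potassium hydroxide, [K+].[OH-]
Why: Retro-Claisen ring opening of the 2-acylcyclohexanone: addition to the ring carbonyl and C1–C2 cleavage give the carboxylate (irreversible) and the acetonyl ketone; no stereocentre is touched.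

**Step 14**
Reactants: 21 the keto acid from step 13
Product: 22 (3S,4S,5R)-3-methyl-3-[(3R)-3-(TBSO)-4-methylpent-4-enyl]-4-(PMBOCH2)-5-(TBSOCH2)octane-1,7-diol (C-7 epimers)
Conditions: LiAlH4, THF, 0 °C → reflux
Reagents that add atoms: none
Why: Hydride reduction of acid and ketone; the methyl ketone is parked as a carbinol (both epimers are reoxidised in step 24).

**Step 15**
Reactants: 22 the diol from step 14
Product: 23 (3S,4S,5R)-7-hydroxy-3-methyl-3-[(3R)-3-(TBSO)-4-methylpent-4-enyl]-4-(PMBOCH2)-5-(TBSOCH2)octanal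
Conditions: TEMPO (10 mol%), PhI(OAc)2, CH2Cl2, rt
Reagents that add atoms: none
Why: Oxoammonium-mediated oxidation is chemoselective for the primary alcohol over the secondary one.

**Step 16**
Reactants: 23 the hydroxy aldehyde from step 15
Product: 24 (4R,5S,6S)-6-methyl-6-[(3R)-3-(TBSO)-4-methylpent-4-enyl]-5-(PMBOCH2)-4-(TBSOCH2)non-8-en-2-ol (C-2 epimers)
Conditions: Ph3PCH3Br, KN(SiMe3)2 (excess), THF, 0 °C → rt
Reagents that add atoms: methyltriphenylphosphonium bromide, C[P+](c1ccccc1)(c1ccccc1)c1ccccc1.[Br-]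
Why: Wittig methylenation turns the aldehyde into the allyl group on the quaternary carbon.

**Step 17**
Reactants: 24 the alkenol from step 16
Product: 25 (4R,5S,6S)-2-(PMBO)-6-methyl-6-[(3R)-3-(TBSO)-4-methylpent-4-enyl]-5-(PMBOCH2)-4-(TBSOCH2)non-8-ene
Conditions: NaH, PMBCl, Bu4NI (cat.), DMF, 0 °C → rt
Reagents that add atoms: 4-methoxybenzyl chloride, COc1ccc(CCl)cc1
Why: Williamson etherification protects the secondary alcohol with the same group as the primary CH2OH so both can be released together later.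

**Step 18**
Reactants: 25 the bis-PMB ether from step 17
Product: 26 the primary alcohol: 25 with CH2OTBS at C-4 converted into CH2OH (secondary allylic OTBS retained)
Conditions: HF·pyridine, pyridine, THF, 0 °C
Reagents that add atoms: none
Why: Buffered HF·pyridine cleaves the primary silyl ether much faster than the hindered secondary allylic one.

**Step 19**
Reactants: 26 the primary alcohol from step 18
Product: 27 the aldehyde: 26 with CH2OH at C-4 oxidised to CHO
Conditions: DMP, CH2Cl2, 0 °C → rt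
Reagents that add atoms: none
Why: Dess–Martin oxidation under non-basic conditions leaves the α-stereocentre intact.

**Step 20**
Reactants: 27 the aldehyde from step 19; 28 (2-bromoallyloxy)(tert-butyl)dimethylsilane
Product: 29 the allylic alcohol: 27 with CHO converted into CH(OH)C(=CH2)CH2OTBS (carbinol epimers)
Conditions: CrCl2 (4 equiv), NiCl2 (1 mol%), DMF, rt
Reagents that add atoms: none
Why: Nozaki–Hiyama–Kishi coupling; the alkenylchromium species adds chemoselectively to the aldehyde without base, so the α-centre does not epimerise.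

**Step 21**
Reactants: 29 the allylic alcohol from step 20
Product: 30 the α-methylene ketone: 29 with CH(OH) oxidised to C=O
Conditions: DMP, CH2Cl2, 0 °C → rt
Reagents that add atoms: none
Why: Dess–Martin oxidation gives the enone partner for metathesis under neutral conditions.

**Step 22**
Reactants: 30 the α-methylene ketone from step 21
Product: 31 (5S,6S,7R)-2-(TBSOCH2)-5-methyl-5-[(3R)-3-(TBSO)-4-methylpent-4-enyl]-6-(PMBOCH2)-7-[2-(PMBO)propyl]cyclohept-2-en-1-one
Conditions: second-generation Hoveyda–Grubbs catalyst (10 mol%), toluene (2 mM), 80 °C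
Reagents that add atoms: none
Why: Ring-closing metathesis between the allyl group and the 1,1-disubstituted enone olefin forms the seven-membered enone with the CH2O substituent in place; the hindered isopropenyl group should stay out.

**Step 23**
Reactants: 31 the cycloheptenone from step 22
Product: 32 (5S,6S,7R)-6-(hydroxymethyl)-7-(2-hydroxypropyl)-2-(TBSOCH2)-5-methyl-5-[(3R)-3-(TBSO)-4-methylpent-4-enyl]cyclohept-2-en-1-one
Conditions: DDQ (2.6 equiv), CH2Cl2/pH 7 buffer, 0 °C → rt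
Reagents that add atoms: none
Why: Oxidative cleavage of both PMB ethers; silyl ethers and the enone are inert.

**Step 24**
Reactants: 32 the diol from step 23
Product: 33 (1S,2R,7S)-4-(TBSOCH2)-7-methyl-7-[(3R)-3-(TBSO)-4-methylpent-4-enyl]-3-oxo-2-(2-oxopropyl)cyclohept-4-ene-1-carbaldehyde
Conditions: DMP (3 equiv), CH2Cl2, 0 °C → rt
Reagents that add atoms: none
Why: One Dess–Martin oxidation turns the primary alcohol into the aldehyde and the secondary one into the methyl ketone, without base.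

**Step 25**
Reactants: 33 the keto aldehyde from step 24
Product: 34 (5S,6S,7R)-2-(TBSOCH2)-5-methyl-5-[(3R)-3-(TBSO)-4-methylpent-4-enyl]-7-(2-oxopropyl)-6-[(E)-2-(4,4,5,5-tetramethyl-1,3,2-dioxaborolan-2-yl)ethenyl]cyclohept-2-en-1-one
Conditions: Cl2CHBpin (2 equiv), CrCl2 (8 equiv), LiI (4 equiv), THF, rt
Reagents that add atoms: 2-(dichloromethyl)-4,4,5,5-tetramethyl-1,3,2-dioxaborolane, ClC(Cl)B1OC(C)(C)C(C)(C)O1
Why: Takai–Utimoto boron olefination is aldehyde-selective (ketones untouched) and gives the (E)-alkenylboronate.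

**Step 26**
Reactants: 34 the alkenylboronate from step 25
Product: 35 potassium (E)-alkenyltrifluoroborate corresponding to 34 (Bpin replaced by BF3K)
Conditions: KHF2, MeOH/H2O, rt
Reagents that add atoms: potassium hydrogen difluoride, [K+].[F-].F
Why: Fluoride exchange gives the bench-stable trifluoroborate with retention of olefin geometry.

**Step 27**
Reactants: 35 the alkenyltrifluoroborate from step 26; 36 3-methylbut-2-enoic acid
Product: 37 bis-TBS ether of the target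
Conditions: Cu(OAc)2 (20 mol%), DMAP (20 mol%), 4 Å MS, O2 (1 atm), MeCN, 50 °C
Reagents that add atoms: none
Why: Copper-catalysed oxidative C–O coupling (Chan–Lam–Evans type) of the carboxylic acid with the alkenyltrifluoroborate is stereoretentive and gives the (E)-enol ester.

**Step 28**
Reactants: 37 bis-TBS ether of the target
Product: 38 (E)-2-{(1S,2R,7S)-4-(hydroxymethyl)-7-[(3R)-3-hydroxy-4-methylpent-4-en-1-yl]-7-methyl-3-oxo-2-(2-oxopropyl)cyclohept-4-en-1-yl}ethenyl 3-methylbut-2-enoate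
Conditions: HF·pyridine, pyridine, THF, 0 °C → rt
Reagents that add atoms: none
Why: Acidic fluoride removes both silyl ethers without acyl transfer from the enol ester or epimerisation next to the ketone.

**Compound list**
1 | 3-chloro-N-methoxy-N-methylpropanamide | CON(C)C(=O)CCCl | starting material
2 | isopropenylmagnesium bromide | C=C(C)[Mg]Br | starting material
3 | 5-chloro-2-methylpent-1-en-3-one | C=C(C)C(=O)CCCl | intermediate
4 | (3R)-5-chloro-2-methylpent-1-en-3-ol | C=C(C)[C@H](O)CCCl | intermediate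
5 | (3R)-3-(TBSO)-5-chloro-2-methylpent-1-ene | C=C(C)[C@H](O[Si](C)(C)C(C)(C)C)CCCl | intermediate
6 | (tert-butyldimethylsilyloxy)acetaldehyde | O=CCO[Si](C)(C)C(C)(C)C | starting material
7 | (triphenylphosphoranylidene)acetaldehyde | O=CC=P(c1ccccc1)(c1ccccc1)c1ccccc1 | starting material
8 | (2E)-4-(TBSO)but-2-enal | O=C/C=C/CO[Si](C)(C)C(C)(C)C | intermediate
9 | allyl acetoacetate | CC(=O)CC(=O)OCC=C | starting material
10 | allyl (3R)-2-acetyl-3-(TBSOCH2)-5-oxopentanoate (C-2 epimers; not isolated) | CC(=O)C(C(=O)OCC=C)[C@H](CO[Si](C)(C)C(C)(C)C)CC=O | intermediate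
11 | allyl (6R)-6-(TBSOCH2)-2-oxocyclohex-3-ene-1-carboxylate (C-1 epimers) | O=C1C=CC[C@@H](CO[Si](C)(C)C(C)(C)C)C1C(=O)OCC=C | intermediate
12 | (5R)-5-(TBSOCH2)cyclohex-2-en-1-one | O=C1C=CC[C@@H](CO[Si](C)(C)C(C)(C)C)C1 | intermediate
13 | (5R,6R)-5-(TBSOCH2)-6-(PMBOCH2)cyclohex-2-en-1-one (5,6-trans) | O=C1C=CC[C@@H](CO[Si](C)(C)C(C)(C)C)[C@@H]1COCc2ccc(OC)cc2 | intermediate
14 | [(3R)-3-(TBSO)-4-methylpent-4-enyl]magnesium chloride (not isolated) | C=C(C)[C@H](O[Si](C)(C)C(C)(C)C)CC[Mg]Cl | intermediate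
15 | (5R,6R)-1-[(3R)-3-(TBSO)-4-methylpent-4-enyl]-5-(TBSOCH2)-6-(PMBOCH2)cyclohex-2-en-1-ol (C-1 epimers) | OC1(CC[C@@H](O[Si](C)(C)C(C)(C)C)C(C)=C)C=CC[C@@H](CO[Si](C)(C)C(C)(C)C)[C@@H]1COCc2ccc(OC)cc2 | intermediate
16 | (4S,5R)-3-[(3R)-3-(TBSO)-4-methylpent-4-enyl]-4-(PMBOCH2)-5-(TBSOCH2)cyclohex-2-en-1-one | O=C1C=C(CC[C@@H](O[Si](C)(C)C(C)(C)C)C(C)=C)[C@@H](COCc2ccc(OC)cc2)[C@H](CO[Si](C)(C)C(C)(C)C)C1 | intermediate
17 | (3R,4S,5R)-3-methyl-3-[(3R)-3-(TBSO)-4-methylpent-4-enyl]-4-(PMBOCH2)-5-(TBSOCH2)-1-(trimethylsilyloxy)cyclohex-1-ene (not isolated) | C[Si](C)(C)OC1=C[C@](C)(CC[C@@H](O[Si](C)(C)C(C)(C)C)C(C)=C)[C@@H](COCc2ccc(OC)cc2)[C@H](CO[Si](C)(C)C(C)(C)C)C1 | intermediate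
18 | (3S,4S,5R)-3-methyl-3-[(3R)-3-(TBSO)-4-methylpent-4-enyl]-4-(PMBOCH2)-5-(TBSOCH2)cyclohexan-1-one (Me cis to CH2OPMB, trans to CH2OTBS) | O=C1C[C@](C)(CC[C@@H](O[Si](C)(C)C(C)(C)C)C(C)=C)[C@@H](COCc2ccc(OC)cc2)[C@H](CO[Si](C)(C)C(C)(C)C)C1 | intermediate
19 | (3S,4S,5S)-2-(1-hydroxyethyl)-5-methyl-5-[(3R)-3-(TBSO)-4-methylpent-4-enyl]-4-(PMBOCH2)-3-(TBSOCH2)cyclohexan-1-one (epimers at C-2 and carbinol) | O=C1C[C@](C)(CC[C@@H](O[Si](C)(C)C(C)(C)C)C(C)=C)[C@@H](COCc2ccc(OC)cc2)[C@H](CO[Si](C)(C)C(C)(C)C)C1C(C)O | intermediate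
20 | (3S,4S,5S)-2-acetyl-5-methyl-5-[(3R)-3-(TBSO)-4-methylpent-4-enyl]-4-(PMBOCH2)-3-(TBSOCH2)cyclohexan-1-one | O=C1C[C@](C)(CC[C@@H](O[Si](C)(C)C(C)(C)C)C(C)=C)[C@@H](COCc2ccc(OC)cc2)[C@H](CO[Si](C)(C)C(C)(C)C)C1C(C)=O | intermediate
21 | (3S,4S,5R)-3-methyl-3-[(3R)-3-(TBSO)-4-methylpent-4-enyl]-4-(PMBOCH2)-5-(TBSOCH2)-7-oxooctanoic acid | OC(=O)C[C@](C)(CC[C@@H](O[Si](C)(C)C(C)(C)C)C(C)=C)[C@@H](COCc1ccc(OC)cc1)[C@H](CO[Si](C)(C)C(C)(C)C)CC(C)=O | intermediate
22 | (3S,4S,5R)-3-methyl-3-[(3R)-3-(TBSO)-4-methylpent-4-enyl]-4-(PMBOCH2)-5-(TBSOCH2)octane-1,7-diol (C-7 epimers) | OCC[C@](C)(CC[C@@H](O[Si](C)(C)C(C)(C)C)C(C)=C)[C@@H](COCc1ccc(OC)cc1)[C@H](CO[Si](C)(C)C(C)(C)C)CC(C)O | intermediate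
23 | (3S,4S,5R)-7-hydroxy-3-methyl-3-[(3R)-3-(TBSO)-4-methylpent-4-enyl]-4-(PMBOCH2)-5-(TBSOCH2)octanal (C-7 epimers) | O=CC[C@](C)(CC[C@@H](O[Si](C)(C)C(C)(C)C)C(C)=C)[C@@H](COCc1ccc(OC)cc1)[C@H](CO[Si](C)(C)C(C)(C)C)CC(C)O | intermediate
24 | (4R,5S,6S)-6-methyl-6-[(3R)-3-(TBSO)-4-methylpent-4-enyl]-5-(PMBOCH2)-4-(TBSOCH2)non-8-en-2-ol (C-2 epimers) | C=CC[C@](C)(CC[C@@H](O[Si](C)(C)C(C)(C)C)C(C)=C)[C@@H](COCc1ccc(OC)cc1)[C@H](CO[Si](C)(C)C(C)(C)C)CC(C)O | intermediate
25 | (4R,5S,6S)-2-(PMBO)-6-methyl-6-[(3R)-3-(TBSO)-4-methylpent-4-enyl]-5-(PMBOCH2)-4-(TBSOCH2)non-8-ene (C-2 epimers) | C=CC[C@](C)(CC[C@@H](O[Si](C)(C)C(C)(C)C)C(C)=C)[C@@H](COCc1ccc(OC)cc1)[C@H](CO[Si](C)(C)C(C)(C)C)CC(C)OCc2ccc(OC)cc2 | intermediate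
26 | (4R,5S,6S)-4-(hydroxymethyl) analogue of 25 (primary alcohol) | C=CC[C@](C)(CC[C@@H](O[Si](C)(C)C(C)(C)C)C(C)=C)[C@@H](COCc1ccc(OC)cc1)[C@H](CO)CC(C)OCc2ccc(OC)cc2 | intermediate
27 | (4R,5S,6S)-4-formyl analogue of 25 (aldehyde) | C=CC[C@](C)(CC[C@@H](O[Si](C)(C)C(C)(C)C)C(C)=C)[C@@H](COCc1ccc(OC)cc1)[C@H](C=O)CC(C)OCc2ccc(OC)cc2 | intermediate
28 | (2-bromoallyloxy)(tert-butyl)dimethylsilane | C=C(Br)CO[Si](C)(C)C(C)(C)C | starting material
29 | (4R,5S,6S)-4-[1-hydroxy-2-(TBSOCH2)prop-2-enyl] analogue of 25 (carbinol epimers) | C=CC[C@](C)(CC[C@@H](O[Si](C)(C)C(C)(C)C)C(C)=C)[C@@H](COCc1ccc(OC)cc1)[C@H](C(O)C(=C)CO[Si](C)(C)C(C)(C)C)CC(C)OCc2ccc(OC)cc2 | intermediate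
30 | (4R,5S,6S)-4-[2-(TBSOCH2)prop-2-enoyl] analogue of 25 (α-methylene ketone) | C=CC[C@](C)(CC[C@@H](O[Si](C)(C)C(C)(C)C)C(C)=C)[C@@H](COCc1ccc(OC)cc1)[C@H](C(=O)C(=C)CO[Si](C)(C)C(C)(C)C)CC(C)OCc2ccc(OC)cc2 | intermediate
31 | (5S,6S,7R)-2-(TBSOCH2)-5-methyl-5-[(3R)-3-(TBSO)-4-methylpent-4-enyl]-6-(PMBOCH2)-7-[2-(PMBO)propyl]cyclohept-2-en-1-one | C=C(C)[C@H](O[Si](C)(C)C(C)(C)C)CC[C@@]1(C)CC=C(CO[Si](C)(C)C(C)(C)C)C(=O)[C@H](CC(C)OCc2ccc(OC)cc2)[C@@H]1COCc3ccc(OC)cc3 | intermediate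
32 | (5S,6S,7R)-6-(hydroxymethyl)-7-(2-hydroxypropyl)-2-(TBSOCH2)-5-methyl-5-[(3R)-3-(TBSO)-4-methylpent-4-enyl]cyclohept-2-en-1-one | C=C(C)[C@H](O[Si](C)(C)C(C)(C)C)CC[C@@]1(C)CC=C(CO[Si](C)(C)C(C)(C)C)C(=O)[C@H](CC(C)O)[C@@H]1CO | intermediate
33 | (1S,2R,7S)-4-(TBSOCH2)-7-methyl-7-[(3R)-3-(TBSO)-4-methylpent-4-enyl]-3-oxo-2-(2-oxopropyl)cyclohept-4-ene-1-carbaldehyde | C=C(C)[C@H](O[Si](C)(C)C(C)(C)C)CC[C@@]1(C)CC=C(CO[Si](C)(C)C(C)(C)C)C(=O)[C@H](CC(C)=O)[C@@H]1C=O | intermediate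
34 | (5S,6S,7R)-2-(TBSOCH2)-5-methyl-5-[(3R)-3-(TBSO)-4-methylpent-4-enyl]-7-(2-oxopropyl)-6-[(E)-2-(pinacolboryl)ethenyl]cyclohept-2-en-1-one | C=C(C)[C@H](O[Si](C)(C)C(C)(C)C)CC[C@@]1(C)CC=C(CO[Si](C)(C)C(C)(C)C)C(=O)[C@H](CC(C)=O)[C@@H]1/C=C/B2OC(C)(C)C(C)(C)O2 | intermediate
35 | potassium (E)-alkenyltrifluoroborate corresponding to 34 | C=C(C)[C@H](O[Si](C)(C)C(C)(C)C)CC[C@@]1(C)CC=C(CO[Si](C)(C)C(C)(C)C)C(=O)[C@H](CC(C)=O)[C@@H]1/C=C/[B-](F)(F)F.[K+] | intermediate
36 | 3-methylbut-2-enoic acid | CC(C)=CC(=O)O | starting material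
37 | bis-TBS ether of the target (secondary allylic OTBS and ring CH2OTBS) | C=C(C)[C@H](O[Si](C)(C)C(C)(C)C)CC[C@@]1(C)CC=C(CO[Si](C)(C)C(C)(C)C)C(=O)[C@H](CC(C)=O)[C@@H]1/C=C/OC(=O)C=C(C)C | intermediate
38 | (E)-2-{(1S,2R,7S)-4-(hydroxymethyl)-7-[(3R)-3-hydroxy-4-methylpent-4-en-1-yl]-7-methyl-3-oxo-2-(2-oxopropyl)cyclohept-4-en-1-yl}ethenyl 3-methylbut-2-enoate | C=C(C)[C@H](O)CC[C@@]1(C)CC=C(CO)C(=O)[C@H](CC(C)=O)[C@@H]1/C=C/OC(=O)C=C(C)C | target

**Step count and risks**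
Total steps: 28. Longest linear sequence: 25 (steps 4–28); the side-chain branch (steps 1–3) joins at step 8.

The three steps most likely to fail:

Step 10 (cuprate methylation). The β-carbon is fully substituted and flanked by a branched neighbour, and the facial outcome rests on the C-5 substituent outweighing the C-4 substituent. The fallback sets out from 16 and comes back at 18. Enone 16 is cyclopropanated with dimethylsulfoxonium methylide (Me3S(O)I, NaH, DMSO; conjugate addition with the same axial preference, then ring closure) to give the cyclopropyl ketone F1. Reductive opening with SmI2 (THF, HMPA, t-BuOH) breaks the cyclopropane bond that overlaps the carbonyl π system and leaves the methyl group on the quaternary carbon, giving 18.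

Step 13 (retro-Claisen ring opening). Hydroxide may attack the acetyl carbonyl and simply return 18, and the hot base stresses the silyl ethers. The fallback sets out from 18 and comes back at 22, building the acetonyl unit by oxidative cleavage instead. The kinetic enolate of 18 (LiN(iPr)2) is hydroxylated with 2-(phenylsulfonyl)-3-phenyloxaziridine to the α-hydroxy ketone F2. Pb(OAc)4 in MeOH/benzene cleaves it to the ester aldehyde F3. Wittig reaction with Ph3P=C(OMe)CH3 at −78 °C gives the enol ether F4, and aqueous oxalic acid hydrolyses it to the keto ester F5. LiAlH4 then gives diol 22.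

Step 22 (ring-closing metathesis to a trisubstituted enone). The 1,1-disubstituted electron-poor olefin is slow, so dimerisation of the allyl group or closure onto the isopropenyl group may compete. The fallback sets out from 27 and comes back at 31. Aldehyde 27 is treated with vinylmagnesium bromide (−78 °C) to give the allylic alcohol F6, which DMP oxidises to the vinyl ketone F7. The fast metathesis of allyl with acryloyl (second-generation Grubbs catalyst, CH2Cl2, 40 °C) gives the unsubstituted cycloheptenone F8. I2/pyridine gives the α-iodoenone F9, Stille coupling with Bu3SnCH2OH (Pd(PPh3)4, CuI, DMF) gives the hydroxymethyl enone F10, and TBSCl/imidazole returns 31.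

**Further compounds**
F1 | step 10 | cyclopropyl ketone: 6-[(3R)-3-(TBSO)-4-methylpent-4-enyl]-5-(PMBOCH2)-4-(TBSOCH2)bicyclo[4.1.0]heptan-2-one, cyclopropane CH2 cis to CH2OPMB | O=C1[C@H]2C[C@@]2(CC[C@@H](O[Si](C)(C)C(C)(C)C)C(C)=C)[C@@H](COCc3ccc(OC)cc3)[C@H](CO[Si](C)(C)C(C)(C)C)C1
F2 | step 13 | α-hydroxy ketone: 18 with OH at C-6 (epimers) | O=C1C[C@](C)(CC[C@@H](O[Si](C)(C)C(C)(C)C)C(C)=C)[C@@H](COCc2ccc(OC)cc2)[C@H](CO[Si](C)(C)C(C)(C)C)C1O
F3 | step 13 | ester aldehyde: methyl (3S,4S)-5-formyl-3-methyl-3-[(3R)-3-(TBSO)-4-methylpent-4-enyl]-4-(PMBOCH2)-6-(TBSO)hexanoate | COC(=O)C[C@](C)(CC[C@@H](O[Si](C)(C)C(C)(C)C)C(C)=C)[C@@H](COCc1ccc(OC)cc1)[C@H](CO[Si](C)(C)C(C)(C)C)C=O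
F4 | step 13 | enol ether: F3 with CHO converted into CH=C(OMe)CH3 (E/Z) | COC(=O)C[C@](C)(CC[C@@H](O[Si](C)(C)C(C)(C)C)C(C)=C)[C@@H](COCc1ccc(OC)cc1)[C@H](CO[Si](C)(C)C(C)(C)C)C=C(C)OC
F5 | step 13 | keto ester: methyl ester of 21 | COC(=O)C[C@](C)(CC[C@@H](O[Si](C)(C)C(C)(C)C)C(C)=C)[C@@H](COCc1ccc(OC)cc1)[C@H](CO[Si](C)(C)C(C)(C)C)CC(C)=O
F6 | step 22 | allylic alcohol: 27 with CHO converted into CH(OH)CH=CH2 (epimers) | C=CC[C@](C)(CC[C@@H](O[Si](C)(C)C(C)(C)C)C(C)=C)[C@@H](COCc1ccc(OC)cc1)[C@H](C(O)C=C)CC(C)OCc2ccc(OC)cc2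
F7 | step 22 | vinyl ketone: F6 oxidised to C(=O)CH=CH2 | C=CC[C@](C)(CC[C@@H](O[Si](C)(C)C(C)(C)C)C(C)=C)[C@@H](COCc1ccc(OC)cc1)[C@H](C(=O)C=C)CC(C)OCc2ccc(OC)cc2
F8 | step 22 | cycloheptenone: 31 without the CH2OTBS group at C-2 | C=C(C)[C@H](O[Si](C)(C)C(C)(C)C)CC[C@@]1(C)CC=CC(=O)[C@H](CC(C)OCc2ccc(OC)cc2)[C@@H]1COCc3ccc(OC)cc3
F9 | step 22 | α-iodoenone: F8 with iodine at C-2 | C=C(C)[C@H](O[Si](C)(C)C(C)(C)C)CC[C@@]1(C)CC=C(I)C(=O)[C@H](CC(C)OCc2ccc(OC)cc2)[C@@H]1COCc3ccc(OC)cc3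
F10 | step 22 | hydroxymethyl enone: F8 with CH2OH at C-2 | C=C(C)[C@H](O[Si](C)(C)C(C)(C)C)CC[C@@]1(C)CC=C(CO)C(=O)[C@H](CC(C)OCc2ccc(OC)cc2)[C@@H]1COCc3ccc(OC)cc3
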